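**Retrosynthetic overview**

1. Atoms carry prostanoid numbers: ester carbon C1, chain C2–C7, ring C8–C12 (C9 ketone, C10 bromine, C12 acetate carbon), chain C13–C20.
2. Enabling feature: the only ring is a 5-alkylidenecyclopent-2-enone whose C9 ketone lies between the exocyclic C7=C8 alkene and the C10=C11 ring alkene, next to the oxygenated quaternary C12. This is the 4π-closure pattern of an allenyl (C7=C8=C9) vinyl (C11=C12) ketone (C10).
3. Disconnection: 24 ⇒ acetate and C10–Br (from the enol triflate of a 1,2-dione enol) ⇒ ring by C9–C10 acylation plus C8–C12 conrotatory closure, in one flask, of an axially chiral α-lithioallenyl ether (C1–C9) on a β-alkoxy enamide (C10–C20).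
4. The allene axis (aR) is relayed to C12 (R) and to the 7Z alkene, and the C1 orthoester becomes the methyl ester in the same acid quench. The 5E alkene comes from (E)-1,2-dichloroethene, the 14Z alkene from syn-carbocupration of acetylene.
5. Order of ring formation: one ring only, the cyclopentenone, closed in step 8.

Key step: step 8

Remark: compounds 1, 2, 4, 9, 10, 12 and 13 are taken as commercial, and the allene axis is obtained by resolution (step 4), with the descriptor (aR) based on O > H at the ether terminus and C > H at the other.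

**Route**

Step 1
Reactants: 1 3-(methoxymethoxy)prop-1-yne; 2 (E)-1,2-dichloroethene
Product: 3 (1E)-1-chloro-5-(methoxymethoxy)pent-1-en-3-yne
Conditions: Pd(PPh3)4 (5 mol%), CuI (10 mol%), n-BuNH2 (2 equiv), 2 (5 equiv), Et2O, rt
Reagents that add atoms: none
Why: Sonogashira coupling with excess (E)-1,2-dichloroethene should stop at the mono-coupled (E)-chloroenyne, because the second C–Cl bond is much less reactive and oxidative addition retains the alkene geometry.

Step 2
Reactants: 3 (1E)-1-chloro-5-(methoxymethoxy)pent-1-en-3-yne; 4 4-bromo-1,1,1-trimethoxybutane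
Product: 6 (4E)-9,9,9-trimethoxy-1-(methoxymethoxy)non-4-en-2-yne, via (4,4,4-trimethoxybutyl)magnesium bromide 5 (not isolated)
Conditions: 4, Mg, THF, rt; then 3, Fe(acac)3 (5 mol%), THF/NMP, 0 °C; basic work-up, Et3N-deactivated silica
Reagents that add atoms: none
Why: Iron-catalysed Kumada cross-coupling of an alkenyl chloride with a primary alkyl Grignard reagent is fast and stereoretentive at 0 °C, and the orthoester and the acetal are inert to the Grignard reagent at this temperature.

Step 3
Reactants: 6 (4E)-9,9,9-trimethoxy-1-(methoxymethoxy)non-4-en-2-yne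
Product: 7 rac-(4E)-9,9,9-trimethoxy-1-(methoxymethoxy)nona-1,2,4-triene
Conditions: KOtBu (20 mol%), 18-crown-6 (20 mol%), THF, 0 °C, monitored; pH 8 buffer quench
Reagents that add atoms: none
Why: Base-catalysed propargyl-to-allenyl ether isomerization (deprotonation at the O-bearing propargylic CH2, reprotonation at C7) should give the vinylallenyl ether, the orthoester offering no acidic or electrophilic site under these conditions.

Step 4
Reactants: 7 rac-(4E)-9,9,9-trimethoxy-1-(methoxymethoxy)nona-1,2,4-triene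
Product: 8 (aR,4E)-9,9,9-trimethoxy-1-(methoxymethoxy)nona-1,2,4-triene
Conditions: preparative HPLC on cellulose tris(3,5-dimethylphenylcarbamate), hexane/i-PrOH (0.1% Et3N)
Reagents that add atoms: none
Why: Chromatographic resolution on a polysaccharide chiral phase is the practical way to a configurationally stable 1,3-disubstituted allenyl ether that has no salt-forming handle, and the unwanted antipode can be re-racemized with KOtBu and recycled.

Step 5
Reactants: 9 methyl (2E)-4-chloro-3-methoxybut-2-enoate; 10 naphthalen-2-ylmethanol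
Product: 11 methyl (2E)-4-chloro-3-(naphthalen-2-ylmethoxy)but-2-enoate
Conditions: PPTS (10 mol%), toluene, 90 °C, MeOH removed over 4 Å molecular sieves
Reagents that add atoms: none
Why: Acid-catalysed enol ether exchange (transetherification through the mixed ketal), driven by removal of methanol, should keep the thermodynamically preferred (E) geometry with the ether oxygen anti to the ester.

Step 6
Reactants: 11 methyl (2E)-4-chloro-3-(naphthalen-2-ylmethoxy)but-2-enoate; 12 pentylmagnesium bromide; 13 acetylene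
Product: 16 methyl (2E,5Z)-3-(naphthalen-2-ylmethoxy)undeca-2,5-dienoate, via pentylcopper 14 (not isolated), via (Z)-hept-1-enylcopper 15 (not isolated)
Conditions: 12, CuBr·SMe2, Et2O, −40 °C; 13, −40 → −25 °C; then 11, P(OEt)3, THF, −40 → 0 °C
Reagents that add atoms: none
Why: Carbocupration of acetylene (Normant) is a syn addition that gives only the (Z)-alkenylcopper, which should displace the activated primary allylic chloride by SN2, so the skipped (Z)-diene is made without passing through a base-labile β,γ-unsaturated carbonyl compound.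

Step 7
Reactants: 16 methyl (2E,5Z)-3-(naphthalen-2-ylmethoxy)undeca-2,5-dienoate
Product: 17 (2E,5Z)-1-(morpholin-4-yl)-3-(naphthalen-2-ylmethoxy)undeca-2,5-dien-1-one
Conditions: morpholine, AlMe3, CH2Cl2, 0 → 40 °C
Reagents that add atoms: morpholine, C1COCCN1
Why: Trimethylaluminium-mediated aminolysis (Weinreb-type amidation) converts the ester into the morpholine amide without base, so the doubly activated C13 methylene should not isomerize.

Step 8
Reactants: 8 (aR,4E)-9,9,9-trimethoxy-1-(methoxymethoxy)nona-1,2,4-triene; 17 (2E,5Z)-1-(morpholin-4-yl)-3-(naphthalen-2-ylmethoxy)undeca-2,5-dien-1-one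
Product: 20 methyl (5E,7Z)-7-[(2R)-4-hydroxy-2-(naphthalen-2-ylmethoxy)-2-[(2Z)-oct-2-en-1-yl]-5-oxocyclopent-3-en-1-ylidene]hept-5-enoate, via lithioallene 18 (not isolated), via allenyl vinyl ketone 19 (not isolated)
Conditions: 8, n-BuLi (1.05 equiv), THF, −78 °C; 17, −78 °C; then 0.5 M aq. HCl/THF, −78 → 0 °C
Reagents that add atoms: water, O
Why: Proposed new method: the allene-ether Nazarov cyclopentannelation (acylation of an α-lithioallenyl ether by a morpholine enamide, then acid-triggered cationic 4π closure) is established for β-alkyl and β-aryl enamides but not for a β-alkoxy enamide that must close onto an oxygen-bearing terminus; its closest known relatives are that cyclopentannelation itself and the Piancatelli rearrangement, whose 2,5-dioxygenated pentadienyl cation has the same oxygen pattern and closes to 4-oxygenated cyclopentenones, also with an alkyl group on the oxygenated terminus. Mechanism: 18 adds to the amide carbonyl (C9–C10), acid collapses the lithium aminal to ketone 19 and protonates it, and the pentadienyl cation C8=C9–C10–C11=C12 closes by thermal conrotation (C8–C12, formally 5-endo but allowed as a 4π electrocyclization) to the cyclopentenone, the only ring formed. The oxocarbenium ion at C9 then loses its methoxymethyl group to give the ketone, C10 stays as the enol, and the same aqueous acid hydrolyses the orthoester to the methyl ester. The C12 stereocentre is set by axial-to-central chirality transfer: the C6 substituent on the distal allene carbon C7 must rotate away from the incoming C12 terminus, which fixes the sense of conrotation, so the (aR) axis with the (2E) enamide (chain CH2 inside, ether oxygen outside) should give (12R) and at the same time place C6 cis to C9 (7Z). The step needs 1,2-addition instead of conjugate addition or deprotonation at C13, secured by the fully substituted, donor-deactivated β-carbon and by −78 °C, and it needs closure to outrun loss of the C12 ether group from the cation, secured by a naphthylmethyl group that does not ionize readily, by the nucleophilic enol-ether carbon C8 and by release of allene strain.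

Step 9
Reactants: 20 methyl (5E,7Z)-7-[(2R)-4-hydroxy-2-(naphthalen-2-ylmethoxy)-2-[(2Z)-oct-2-en-1-yl]-5-oxocyclopent-3-en-1-ylidene]hept-5-enoate
Product: 21 methyl (5E,7Z)-7-[(2R)-2-(naphthalen-2-ylmethoxy)-2-[(2Z)-oct-2-en-1-yl]-5-oxo-4-{[(trifluoromethyl)sulfonyl]oxy}cyclopent-3-en-1-ylidene]hept-5-enoate
Conditions: PhNTf2, Et3N, DMAP (cat.), CH2Cl2, −20 → 0 °C
Reagents that add atoms: N-phenylbis(trifluoromethanesulfonimide), O=S(=O)(N(c1ccccc1)S(=O)(=O)C(F)(F)F)C(F)(F)F
Why: O-Sulfonylation (triflation) of the acidic enol of the 1,2-dione should be selective, since the only other oxygen functions are an ether and esters, and fast trapping at low temperature keeps the enolate from expelling the C12 alkoxide.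

Step 10
Reactants: 21 methyl (5E,7Z)-7-[(2R)-2-(naphthalen-2-ylmethoxy)-2-[(2Z)-oct-2-en-1-yl]-5-oxo-4-{[(trifluoromethyl)sulfonyl]oxy}cyclopent-3-en-1-ylidene]hept-5-enoate
Product: 22 methyl (5E,7Z)-7-[(2R)-4-bromo-2-(naphthalen-2-ylmethoxy)-2-[(2Z)-oct-2-en-1-yl]-5-oxocyclopent-3-en-1-ylidene]hept-5-enoate
Conditions: Ni(OAc)2·4H2O (10 mol%), 1,5-cyclooctadiene (25 mol%), Zn (20 mol%), LiBr (3 equiv), DMA/THF, rt
Reagents that add atoms: lithium bromide, [Li+].[Br-]
Why: Nickel-catalysed triflate-to-halide exchange of an enol triflate (oxidative addition, triflate–bromide exchange at nickel, C–Br reductive elimination) runs at room temperature and puts bromine exactly at C10 without any electrophilic bromine that could attack the four alkenes.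

Step 11
Reactants: 22 methyl (5E,7Z)-7-[(2R)-4-bromo-2-(naphthalen-2-ylmethoxy)-2-[(2Z)-oct-2-en-1-yl]-5-oxocyclopent-3-en-1-ylidene]hept-5-enoate
Product: 23 methyl (5E,7Z)-7-[(2R)-4-bromo-2-hydroxy-2-[(2Z)-oct-2-en-1-yl]-5-oxocyclopent-3-en-1-ylidene]hept-5-enoate
Conditions: DDQ, CH2Cl2/pH 7 phosphate buffer, 0 °C → rt
Reagents that add atoms: none
Why: Oxidative cleavage of the 2-naphthylmethyl ether with DDQ (hydride abstraction at the benzylic CH2, hydrolysis of the oxocarbenium ion) should free the tertiary alcohol without acid, so the doubly allylic C12–O bond is not ionized and the stereocentre is untouched.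

Step 12
Reactants: 23 methyl (5E,7Z)-7-[(2R)-4-bromo-2-hydroxy-2-[(2Z)-oct-2-en-1-yl]-5-oxocyclopent-3-en-1-ylidene]hept-5-enoate
Product: 24 methyl (5E,7Z)-7-[(2R)-2-(acetyloxy)-4-bromo-2-[(2Z)-oct-2-en-1-yl]-5-oxocyclopent-3-en-1-ylidene]hept-5-enoate
Conditions: Ac2O, Et3N, DMAP, CH2Cl2, rt
Reagents that add atoms: acetic anhydride, CC(=O)OC(C)=O
Why: DMAP-catalysed acylation of the hindered tertiary allylic alcohol (nucleophilic catalysis through the N-acetylpyridinium ion) installs the acetate with retention, because the C12–O bond is not broken.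

**Compound list**

1 | 3-(methoxymethoxy)prop-1-yne | C#CCOCOC | starting material
2 | (E)-1,2-dichloroethene | Cl/C=C/Cl | starting material
3 | (1E)-1-chloro-5-(methoxymethoxy)pent-1-en-3-yne | Cl/C=C/C#CCOCOC | intermediate
4 | 4-bromo-1,1,1-trimethoxybutane | BrCCCC(OC)(OC)OC | starting material
5 | (4,4,4-trimethoxybutyl)magnesium bromide | Br[Mg]CCCC(OC)(OC)OC | intermediate
6 | (4E)-9,9,9-trimethoxy-1-(methoxymethoxy)non-4-en-2-yne | COCOCC#C/C=C/CCCC(OC)(OC)OC | intermediate
7 | rac-(4E)-9,9,9-trimethoxy-1-(methoxymethoxy)nona-1,2,4-triene | [H]C(OCOC)=C=C([H])/C=C/CCCC(OC)(OC)OC | intermediate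
8 | (aR,4E)-9,9,9-trimethoxy-1-(methoxymethoxy)nona-1,2,4-triene | [H]C(OCOC)=[C@@]=C([H])/C=C/CCCC(OC)(OC)OC | intermediate
9 | methyl (2E)-4-chloro-3-methoxybut-2-enoate | ClC/C(OC)=C\C(=O)OC | starting material
10 | naphthalen-2-ylmethanol | OCc1ccc2ccccc2c1 | starting material
11 | methyl (2E)-4-chloro-3-(naphthalen-2-ylmethoxy)but-2-enoate | ClC/C(OCc1ccc2ccccc2c1)=C\C(=O)OC | intermediate
12 | pentylmagnesium bromide | CCCCC[Mg]Br | starting material
13 | acetylene | C#C | starting material
14 | pentylcopper | CCCCC[Cu] | intermediate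
15 | (Z)-hept-1-enylcopper | CCCCC/C=C\[Cu] | intermediate
16 | methyl (2E,5Z)-3-(naphthalen-2-ylmethoxy)undeca-2,5-dienoate | CCCCC/C=C\C/C(OCc1ccc2ccccc2c1)=C\C(=O)OC | intermediate
17 | (2E,5Z)-1-(morpholin-4-yl)-3-(naphthalen-2-ylmethoxy)undeca-2,5-dien-1-one | CCCCC/C=C\C/C(OCc1ccc2ccccc2c1)=C\C(=O)N1CCOCC1 | intermediate
18 | [(aR,4E)-9,9,9-trimethoxy-1-(methoxymethoxy)nona-1,2,4-trien-1-yl]lithium (lithioallene) | [Li]C(OCOC)=[C@@]=C([H])/C=C/CCCC(OC)(OC)OC | intermediate
19 | (5E,11E,14Z,aR)-1,1,1-trimethoxy-9-(methoxymethoxy)-12-(naphthalen-2-ylmethoxy)icosa-5,7,8,11,14-pentaen-10-one (allenyl vinyl ketone) | O=C(/C=C(\C/C=C\CCCCC)OCc1ccc2ccccc2c1)C(OCOC)=[C@@]=C([H])/C=C/CCCC(OC)(OC)OC | intermediate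
20 | methyl (5E,7Z)-7-[(2R)-4-hydroxy-2-(naphthalen-2-ylmethoxy)-2-[(2Z)-oct-2-en-1-yl]-5-oxocyclopent-3-en-1-ylidene]hept-5-enoate | CCCCC/C=C\C[C@@]1(OCc2ccc3ccccc3c2)C=C(O)C(=O)/C1=C\C=C\CCCC(=O)OC | intermediate
21 | methyl (5E,7Z)-7-[(2R)-2-(naphthalen-2-ylmethoxy)-2-[(2Z)-oct-2-en-1-yl]-5-oxo-4-{[(trifluoromethyl)sulfonyl]oxy}cyclopent-3-en-1-ylidene]hept-5-enoate | CCCCC/C=C\C[C@@]1(OCc2ccc3ccccc3c2)C=C(OS(=O)(=O)C(F)(F)F)C(=O)/C1=C\C=C\CCCC(=O)OC | intermediate
22 | methyl (5E,7Z)-7-[(2R)-4-bromo-2-(naphthalen-2-ylmethoxy)-2-[(2Z)-oct-2-en-1-yl]-5-oxocyclopent-3-en-1-ylidene]hept-5-enoate | CCCCC/C=C\C[C@@]1(OCc2ccc3ccccc3c2)C=C(Br)C(=O)/C1=C\C=C\CCCC(=O)OC | intermediate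
23 | methyl (5E,7Z)-7-[(2R)-4-bromo-2-hydroxy-2-[(2Z)-oct-2-en-1-yl]-5-oxocyclopent-3-en-1-ylidene]hept-5-enoate | CCCCC/C=C\C[C@@]1(O)C=C(Br)C(=O)/C1=C\C=C\CCCC(=O)OC | intermediate
24 | methyl (5E,7Z)-7-[(2R)-2-(acetyloxy)-4-bromo-2-[(2Z)-oct-2-en-1-yl]-5-oxocyclopent-3-en-1-ylidene]hept-5-enoate | CCCCC/C=C\C[C@@]1(OC(C)=O)C=C(Br)C(=O)/C1=C\C=C\CCCC(=O)OC | target

**Step count and risks**

Total steps: 12. Longest linear sequence: 9 (steps 1–4, then 8–12).

Most likely to fail:

1. Step 8 (proposed new method). The lithioallene may act as a base at C13 of 17 instead of adding to the carbonyl. The oxygen-stabilised cation may lose its ether group or be hydrolysed before it closes. The relay of the axis to C12 may be incomplete.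
Fallback, known reactions only, setting out from 15 and from 5 and rejoining at 23: the ring is made first and the chains are attached by established cyclopentenone chemistry. Copper reagent 15 is alkylated with commercial 5-(chloromethyl)furan-2-carbaldehyde to give 5-[(2Z)-oct-2-en-1-yl]furan-2-carbaldehyde F1, which NaBH4 reduces to {5-[(2Z)-oct-2-en-1-yl]furan-2-yl}methanol F2. A Piancatelli rearrangement (H2O, ZnCl2, 100 °C) should convert F2 into rac-4-hydroxy-4-[(2Z)-oct-2-en-1-yl]cyclopent-2-en-1-one F3. Nucleophilic epoxidation (H2O2, NaOH, MeOH, 0 °C) gives rac-4-hydroxy-4-[(2Z)-oct-2-en-1-yl]-6-oxabicyclo[3.1.0]hexan-2-one F4. Opening with aqueous HBr and dehydration gives rac-2-bromo-4-hydroxy-4-[(2Z)-oct-2-en-1-yl]cyclopent-2-en-1-one F5, without electrophilic bromine. Grignard reagent 5 and 3-(dimethylamino)acrolein, then aqueous acid, give methyl (5E)-7-oxohept-5-enoate F6. The dianion of F5 (LiN(iPr)2, 2.2 equiv, THF, −78 °C) is condensed with F6 to methyl (5E)-7-{3-bromo-5-hydroxy-5-[(2Z)-oct-2-en-1-yl]-2-oxocyclopent-3-en-1-yl}-7-hydroxyhept-5-enoate F7. Dehydration (MsCl, Et3N, then DBU) gives rac-methyl (5E,7Z)-7-{4-bromo-2-hydroxy-2-[(2Z)-oct-2-en-1-yl]-5-oxocyclopent-3-en-1-ylidene}hept-5-enoate F8 together with its 7E isomer. The 7Z isomer is separated, the 7E isomer is re-equilibrated with light, and chromatography on a chiral phase gives 23.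

2. Step 3. The isomerization may run on past the allene into the fully conjugated trienyl ether through deprotonation at the C4 methylene, or the vinylallene may oligomerize.
Fallback, setting out from 3 and rejoining at 7: the order of isomerization and cross-coupling is inverted. Chloroenyne 3 has no acidic C–H other than the propargylic CH2. It is isomerized first (KOtBu, 18-crown-6, THF, −20 °C) to (4E)-5-chloro-1-(methoxymethoxy)penta-1,2,4-triene F9. The alkenyl chloride of F9 is then coupled with Grignard reagent 5 under Fe(acac)3 catalysis to give 7, so the C4 methylene enters only after the base step.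

3. Step 10. Low-valent nickel and zinc may reduce the dienone or insert into the allylic C12–O bond, or the triflate–bromide exchange may stall.
Fallback, setting out from 21 and rejoining at 22: stannylation and bromodestannylation. Pd(PPh3)4, Me3SnSnMe3 and LiCl in THF at 60 °C should give methyl (5E,7Z)-7-[(2R)-2-(naphthalen-2-ylmethoxy)-2-[(2Z)-oct-2-en-1-yl]-5-oxo-4-(trimethylstannyl)cyclopent-3-en-1-ylidene]hept-5-enoate F10. Ipso-bromination of F10 with NBS in CH2Cl2 at −78 °C gives 22.

Further compounds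

F1 | step 8 | 5-[(2Z)-oct-2-en-1-yl]furan-2-carbaldehyde | CCCCC/C=C\Cc1ccc(C=O)o1
F2 | step 8 | {5-[(2Z)-oct-2-en-1-yl]furan-2-yl}methanol | CCCCC/C=C\Cc1ccc(CO)o1
F3 | step 8 | rac-4-hydroxy-4-[(2Z)-oct-2-en-1-yl]cyclopent-2-en-1-one | CCCCC/C=C\CC1(O)C=CC(=O)C1
F4 | step 8 | rac-4-hydroxy-4-[(2Z)-oct-2-en-1-yl]-6-oxabicyclo[3.1.0]hexan-2-one | O=C1CC(O)(C/C=C\CCCCC)C2OC12
F5 | step 8 | rac-2-bromo-4-hydroxy-4-[(2Z)-oct-2-en-1-yl]cyclopent-2-en-1-one | CCCCC/C=C\CC1(O)C=C(Br)C(=O)C1
F6 | step 8 | methyl (5E)-7-oxohept-5-enoate | COC(=O)CCC/C=C/C=O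
F7 | step 8 | methyl (5E)-7-{3-bromo-5-hydroxy-5-[(2Z)-oct-2-en-1-yl]-2-oxocyclopent-3-en-1-yl}-7-hydroxyhept-5-enoate | CCCCC/C=C\CC1(O)C=C(Br)C(=O)C1C(O)/C=C/CCCC(=O)OC
F8 | step 8 | rac-methyl (5E,7Z)-7-{4-bromo-2-hydroxy-2-[(2Z)-oct-2-en-1-yl]-5-oxocyclopent-3-en-1-ylidene}hept-5-enoate | CCCCC/C=C\CC1(O)C=C(Br)C(=O)/C1=C\C=C\CCCC(=O)OC
F9 | step 3 | (4E)-5-chloro-1-(methoxymethoxy)penta-1,2,4-triene | [H]C(OCOC)=C=C([H])/C=C/Cl
F10 | step 10 | methyl (5E,7Z)-7-[(2R)-2-(naphthalen-2-ylmethoxy)-2-[(2Z)-oct-2-en-1-yl]-5-oxo-4-(trimethylstannyl)cyclopent-3-en-1-ylidene]hept-5-enoate | CCCCC/C=C\C[C@@]1(OCc2ccc3ccccc3c2)C=C([Sn](C)(C)C)C(=O)/C1=C\C=C\CCCC(=O)OC
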